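**Retrosynthetic overview**
1. Target acid ← methyl ester 25. The 1,2-dioxane (ring B, formed last) is closed by a catalyst-controlled 6-exo peroxa-Michael addition of the C6 hydroperoxide to the C2=C3 enoate, which sets C3.
2. C6 hydroperoxide ← invertive displacement of the threo C6 triflate by a protected hydroperoxide.
3. Oxolane (ring A, formed first) with C6 and C7 ← Re2O7 syn-oxidative cyclisation of the (10R)-(E)-5-hydroxyalkene 20.
4. C10 carbinol ← CuI-catalysed opening of (S)-epoxide 10 by the triene Grignard reagent; the epoxide comes from an organocatalytic aldehyde α-chlorination, which sets the first stereocentre.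
5. (E)-C6=C7 ← Johnson–Claisen rearrangement; (17Z,19E)-diene ← Z-selective Wittig reaction of a chlorohexyl ylide with (2E)-hepta-2,6-dienal.

Assumption: the α-chlorination follows the usual face-shielding model for 2,5-diarylpyrrolidines ((2S,5S)-amine gives the (R)-chloride); if the sense proves opposite, the mirror-image amine is used and nothing else changes.

**Step 1**
Reactants: 1 2-(3-chloropropyl)-1,3-dioxolane; 2 acrolein (prop-2-enal)
Product: 4 rac-6-(1,3-dioxolan-2-yl)hex-1-en-3-ol, via Grignard reagent 3 (not isolated)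
Conditions: Mg, BrCH2CH2Br (cat.), THF, reflux; then 2, THF, −78 °C → 0 °C; aq NH4Cl
Reagents that add atoms: none
Why: Grignard 1,2-addition to the enal; the racemic carbinol centre becomes an sp2 carbon in step 2, so no stereocontrol is needed here.

**Step 2**
Reactants: 4 rac-6-(1,3-dioxolan-2-yl)hex-1-en-3-ol
Product: 7 ethyl (4E)-9-oxonon-4-enoate, via allyl ketene acetal 5 (not isolated), via dioxolane ester 6 (not isolated)
Conditions: MeC(OEt)3 (6 equiv), EtCO2H (5 mol%), 140 °C, EtOH distilled off; concentrate; then 2 M HCl, THF, rt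
Reagents that add atoms: triethyl orthoacetate CC(OCC)(OCC)OCC; water O
Why: Johnson–Claisen [3,3] rearrangement through a chair transition state with the chain equatorial gives the (E)-alkene (>95:5), and the aqueous acid then hydrolyses the acetal (and any exchanged acetals) to the aldehyde.

**Step 3**
Reactants: 7 ethyl (4E)-9-oxonon-4-enoate
Product: 10 ethyl (4E)-7-[(2S)-oxiran-2-yl]hept-4-enoate, via chloroaldehyde 8 (not isolated), via chlorohydrin 9 (not isolated)
Conditions: N-chlorosuccinimide (1.3 equiv), (2S,5S)-2,5-diphenylpyrrolidine (10 mol%), CH2Cl2, 0 °C → rt; then NaBH4, EtOH, 0 °C; then NaOEt, EtOH, 0 °C → rt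
Reagents that add atoms: none
Why: enamine-catalysed asymmetric α-chlorination, in which the C2-symmetric amine shields one enamine face to give the (R)-chloride (about 94% ee expected, first stereocentre); immediate reduction prevents racemisation and intramolecular Williamson closure with inversion gives the (S)-epoxide.

**Step 4**
Reactants: 11 1-bromo-6-chlorohexane
Product: 12 (6-chlorohexyl)triphenylphosphonium bromide
Conditions: PPh3 (1.0 equiv), toluene, 110 °C, 24 h
Reagents that add atoms: triphenylphosphine c1ccc(cc1)P(c1ccccc1)c1ccccc1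
Why: SN2 quaternisation occurs selectively at the C–Br terminus because bromide is displaced far faster than chloride.

**Step 5**
Reactants: 13 pent-4-enal
Product: 14 (2E)-hepta-2,6-dienal
Conditions: Ph3P=CHCHO (1.0 equiv), toluene, 80 °C
Reagents that add atoms: (triphenylphosphoranylidene)acetaldehyde O=CC=P(c1ccccc1)(c1ccccc1)c1ccccc1
Why: Wittig two-carbon homologation with a stabilised ylide is E-selective, and a slight excess of 13 limits double homologation.

**Step 6**
Reactants: 12 (6-chlorohexyl)triphenylphosphonium bromide; 14 (2E)-hepta-2,6-dienal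
Product: 16 (5E,7Z)-13-chlorotrideca-1,5,7-triene, via phosphonium ylide 15 (not isolated)
Conditions: NaN(SiMe3)2 (1.0 equiv), THF, −78 °C, 30 min; then 14, −78 °C → rt
Reagents that add atoms: none
Why: salt-free Wittig reaction of a non-stabilised ylide under kinetic control gives the new (Z)-alkene (typically ≥92:8) and leaves the (E)-alkene of the enal unchanged; at −78 °C the ylide does not alkylate the primary chloride.

**Step 7**
Reactants: 16 (5E,7Z)-13-chlorotrideca-1,5,7-triene; 10 ethyl (4E)-7-[(2S)-oxiran-2-yl]hept-4-enoate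
Product: 18 ethyl (4E,8R,15Z,17E)-8-hydroxydocosa-4,15,17,21-tetraenoate, via triene Grignard reagent 17 (not isolated)
Conditions: Mg, BrCH2CH2Br (cat.), THF, reflux; then added slowly to 10, CuI (10 mol%), THF, −40 °C → −20 °C; aq NH4Cl
Reagents that add atoms: none
Why: copper-catalysed Grignard opening of a terminal epoxide (SN2 at the CH2 terminus) leaves the C–O stereocentre untouched, and at −40 °C with slow addition the epoxide is consumed faster than the ethyl ester is attacked.

**Step 8**
Reactants: 18 ethyl (4E,8R,15Z,17E)-8-hydroxydocosa-4,15,17,21-tetraenoate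
Product: 20 methyl (2E,6E,10R,17Z,19E)-10-hydroxytetracosa-2,6,17,19,23-pentaenoate, via hydroxy aldehyde 19 (not isolated)
Conditions: iBu2AlH (2.2 equiv), CH2Cl2, −78 °C; then (MeO)2P(O)CH2CO2Me/NaH in THF, −78 °C → rt; aq potassium sodium tartrate (KNaC4H4O6)
Reagents that add atoms: trimethyl phosphonoacetate COC(=O)CP(=O)(OC)OC
Why: one-pot partial reduction and Horner–Wadsworth–Emmons olefination, in which the aluminium hemiacetal releases the aldehyde only as the phosphonate anion traps it to give the (E)-enoate; doing this before ring closure avoids lactonisation or oxa-Michael reactions of a free C6 hydroxyl.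

**Step 9**
Reactants: 20 methyl (2E,6E,10R,17Z,19E)-10-hydroxytetracosa-2,6,17,19,23-pentaenoate
Product: 21 methyl (2E,6S)-6-hydroxy-6-{(2S,5R)-5-[(7Z,9E)-tetradeca-7,9,13-trien-1-yl]oxolan-2-yl}hex-2-enoate
Conditions: Re2O7 (1.5 equiv), 2,6-lutidine (3 equiv), CH2Cl2, 0 °C → rt; aq NaHCO3
Reagents that add atoms: dirhenium heptoxide O=[Re](=O)(=O)O[Re](=O)(=O)=O
Why: rhenium-oxide syn-oxidative cyclisation of a 5-hydroxyalkene, in which the C10 perrhenate ester adds across the (E)-C6=C7 bond on one face to give the 2,5-trans oxolane (C7) and, by syn addition, the threo C6 alcohol; remote alkenes carry no directing hydroxyl and the enoate is too electron-poor to react.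

**Step 10**
Reactants: 21 methyl (2E,6S)-6-hydroxy-6-{(2S,5R)-5-[(7Z,9E)-tetradeca-7,9,13-trien-1-yl]oxolan-2-yl}hex-2-enoate
Product: 23 methyl (2E,6R)-6-[(2-methoxypropan-2-yl)peroxy]-6-{(2S,5R)-5-[(7Z,9E)-tetradeca-7,9,13-trien-1-yl]oxolan-2-yl}hex-2-enoate, via secondary triflate 22 (not isolated)
Conditions: Tf2O (1.2 equiv), 2,6-lutidine (2 equiv), CH2Cl2, −78 °C; cold pentane/silica plug; then 2-methoxyprop-2-yl hydroperoxide (3 equiv), CsOH·H2O (2.5 equiv), DMF, −20 °C → 0 °C
Reagents that add atoms: 2-methoxyprop-2-yl hydroperoxide COC(C)(C)OO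
Why: SN2 displacement of a secondary triflate by a caesium peroxide anion inverts C6 to the required erythro relationship with C7; the weakly basic α-nucleophile favours substitution over elimination and, being protected, cannot cyclise onto the enoate.

**Step 11**
Reactants: 23 methyl (2E,6R)-6-[(2-methoxypropan-2-yl)peroxy]-6-{(2S,5R)-5-[(7Z,9E)-tetradeca-7,9,13-trien-1-yl]oxolan-2-yl}hex-2-enoate
Product: 24 methyl (2E,6R)-6-hydroperoxy-6-{(2S,5R)-5-[(7Z,9E)-tetradeca-7,9,13-trien-1-yl]oxolan-2-yl}hex-2-enoate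
Conditions: AcOH/THF/H2O (4:2:1), rt
Reagents that add atoms: none
Why: acid hydrolysis of the peroxyketal releases the hydroperoxide without touching the C6–O bond and, in the absence of base, without premature cyclisation.

**Step 12**
Reactants: 24 methyl (2E,6R)-6-hydroperoxy-6-{(2S,5R)-5-[(7Z,9E)-tetradeca-7,9,13-trien-1-yl]oxolan-2-yl}hex-2-enoate
Product: 25 methyl 2-[(3R,6R)-6-{(2S,5R)-5-[(7Z,9E)-tetradeca-7,9,13-trien-1-yl]oxolan-2-yl}-1,2-dioxan-3-yl]acetate
Conditions: quinidine- or quinine-derived 9-epi-squaramide 3-{[3,5-bis(trifluoromethyl)phenyl]amino}-4-[(6′-methoxycinchonan-9-yl)amino]cyclobut-3-ene-1,2-dione (10 mol%, the pseudo-enantiomer that gives the (3R) product being chosen by trial), toluene, −20 °C; AcOH quench at −20 °C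
Reagents that add atoms: none
Why: Proposed new method: catalyst-controlled 6-exo-trig peroxa-Michael cyclisation in which the quinuclidine nitrogen acts as general base for the hydroperoxide while the squaramide N–H bonds bind the enoate carbonyl, so that the chiral ion pair delivers the distal peroxide oxygen to the Re face of C3 (3R, trans-dioxane) under kinetic control against the substrate's preference for the cis ring, with fast enolate protonation by the ammonium preventing O–O cleavage; the closest known reactions are the amine-mediated, non-selective hydroperoxide–enoate cyclisation to 1,2-dioxane-3-acetates, cinchona-amine-catalysed asymmetric peroxidation of enones and squaramide-catalysed intramolecular oxa-Michael additions.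

**Step 13**
Reactants: 25 methyl 2-[(3R,6R)-6-{(2S,5R)-5-[(7Z,9E)-tetradeca-7,9,13-trien-1-yl]oxolan-2-yl}-1,2-dioxan-3-yl]acetate
Product: 26 2-[(3R,6R)-6-{(2S,5R)-5-[(7Z,9E)-tetradeca-7,9,13-trien-1-yl]oxolan-2-yl}-1,2-dioxan-3-yl]acetic acid
Conditions: LiOH (3 equiv), THF/H2O (3:1), 0 °C; then 1 M HCl to pH 3 at 0 °C
Reagents that add atoms: lithium hydroxide [Li+].[OH-]
Why: mild saponification of the methyl ester, a standard last step for 1,2-dioxane-3-acetates; the carboxylate formed resists retro-Michael opening, so C3 and the O–O bond survive.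

**Compound list**
1 | 2-(3-chloropropyl)-1,3-dioxolane | ClCCCC1OCCO1 | starting material
2 | acrolein (prop-2-enal) | C=CC=O | starting material
3 | [3-(1,3-dioxolan-2-yl)propyl]magnesium chloride | Cl[Mg]CCCC1OCCO1 | intermediate
4 | rac-6-(1,3-dioxolan-2-yl)hex-1-en-3-ol | C=CC(O)CCCC1OCCO1 | intermediate
5 | 2-{4-[(1-ethoxyethenyl)oxy]hex-5-en-1-yl}-1,3-dioxolane (allyl ketene acetal) | C=C(OCC)OC(C=C)CCCC1OCCO1 | intermediate
6 | ethyl (4E)-8-(1,3-dioxolan-2-yl)oct-4-enoate | CCOC(=O)CC/C=C/CCCC1OCCO1 | intermediate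
7 | ethyl (4E)-9-oxonon-4-enoate | CCOC(=O)CC/C=C/CCCC=O | intermediate
8 | ethyl (4E,8R)-8-chloro-9-oxonon-4-enoate | CCOC(=O)CC/C=C/CC[C@@H](Cl)C=O | intermediate
9 | ethyl (4E,8R)-8-chloro-9-hydroxynon-4-enoate | CCOC(=O)CC/C=C/CC[C@@H](Cl)CO | intermediate
10 | ethyl (4E)-7-[(2S)-oxiran-2-yl]hept-4-enoate | CCOC(=O)CC/C=C/CC[C@H]1CO1 | intermediate
11 | 1-bromo-6-chlorohexane | ClCCCCCCBr | starting material
12 | (6-chlorohexyl)triphenylphosphonium bromide | ClCCCCCC[P+](c1ccccc1)(c1ccccc1)c1ccccc1.[Br-] | intermediate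
13 | pent-4-enal | C=CCCC=O | starting material
14 | (2E)-hepta-2,6-dienal | C=CCC/C=C/C=O | intermediate
15 | (6-chlorohexylidene)triphenylphosphorane | ClCCCCCC=P(c1ccccc1)(c1ccccc1)c1ccccc1 | intermediate
16 | (5E,7Z)-13-chlorotrideca-1,5,7-triene | C=CCC/C=C/C=C\CCCCCCl | intermediate
17 | [(6Z,8E)-trideca-6,8,12-trien-1-yl]magnesium chloride | C=CCC/C=C/C=C\CCCCC[Mg]Cl | intermediate
18 | ethyl (4E,8R,15Z,17E)-8-hydroxydocosa-4,15,17,21-tetraenoate | C=CCC/C=C/C=C\CCCCCC[C@@H](O)CC/C=C/CCC(=O)OCC | intermediate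
19 | (4E,8R,15Z,17E)-8-hydroxydocosa-4,15,17,21-tetraenal | C=CCC/C=C/C=C\CCCCCC[C@@H](O)CC/C=C/CCC=O | intermediate
20 | methyl (2E,6E,10R,17Z,19E)-10-hydroxytetracosa-2,6,17,19,23-pentaenoate | C=CCC/C=C/C=C\CCCCCC[C@@H](O)CC/C=C/CC/C=C/C(=O)OC | intermediate
21 | methyl (2E,6S)-6-hydroxy-6-{(2S,5R)-5-[(7Z,9E)-tetradeca-7,9,13-trien-1-yl]oxolan-2-yl}hex-2-enoate | C=CCC/C=C/C=C\CCCCCC[C@@H]1CC[C@@H]([C@@H](O)CC/C=C/C(=O)OC)O1 | intermediate
22 | methyl (2E,6S)-6-{(2S,5R)-5-[(7Z,9E)-tetradeca-7,9,13-trien-1-yl]oxolan-2-yl}-6-{[(trifluoromethyl)sulfonyl]oxy}hex-2-enoate | C=CCC/C=C/C=C\CCCCCC[C@@H]1CC[C@@H]([C@@H](OS(=O)(=O)C(F)(F)F)CC/C=C/C(=O)OC)O1 | intermediate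
23 | methyl (2E,6R)-6-[(2-methoxypropan-2-yl)peroxy]-6-{(2S,5R)-5-[(7Z,9E)-tetradeca-7,9,13-trien-1-yl]oxolan-2-yl}hex-2-enoate | C=CCC/C=C/C=C\CCCCCC[C@@H]1CC[C@@H]([C@H](OOC(C)(C)OC)CC/C=C/C(=O)OC)O1 | intermediate
24 | methyl (2E,6R)-6-hydroperoxy-6-{(2S,5R)-5-[(7Z,9E)-tetradeca-7,9,13-trien-1-yl]oxolan-2-yl}hex-2-enoate | C=CCC/C=C/C=C\CCCCCC[C@@H]1CC[C@@H]([C@H](OO)CC/C=C/C(=O)OC)O1 | intermediate
25 | methyl 2-[(3R,6R)-6-{(2S,5R)-5-[(7Z,9E)-tetradeca-7,9,13-trien-1-yl]oxolan-2-yl}-1,2-dioxan-3-yl]acetate | C=CCC/C=C/C=C\CCCCCC[C@@H]1CC[C@@H]([C@H]2CC[C@H](CC(=O)OC)OO2)O1 | intermediate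
26 | 2-[(3R,6R)-6-{(2S,5R)-5-[(7Z,9E)-tetradeca-7,9,13-trien-1-yl]oxolan-2-yl}-1,2-dioxan-3-yl]acetic acid | C=CCC/C=C/C=C\CCCCCC[C@@H]1CC[C@@H]([C@H]2CC[C@H](CC(=O)O)OO2)O1 | target

**Step count**
Total: 13 steps. Longest linear sequence: 10 steps (1 → 2 → 3 → 7 → 8 → 9 → 10 → 11 → 12 → 13); steps 4–6 are the side-chain branch that joins at step 7.

**Three steps most likely to fail**

Step 12 (new peroxa-Michael cyclisation). The catalyst must override the intrinsic preference for the cis-3,6 ring. Other risks are slow turnover at low temperature, retro-Michael equilibration and base-induced Kornblum–DeLaMare fragmentation. The fallback sets out from 24 and comes back at 25. It gives up catalyst control and uses the known amine-mediated ring closure: 24 is treated with Et2NH in CF3CH2OH at rt, which under substrate control gives 25 together with its C3 epimer methyl 2-[(3S,6R)-6-{(2S,5R)-5-[(7Z,9E)-tetradeca-7,9,13-trien-1-yl]oxolan-2-yl}-1,2-dioxan-3-yl]acetate F1. The two are separated by preparative HPLC, and F1 is returned to the amine conditions (retro-Michael and re-addition) to regenerate the mixture.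

Step 10 (triflate displacement by the peroxide anion). SN2 at a secondary carbon next to the oxolane oxygen is slowed inductively and competes with elimination and with participation of the ring oxygen. The fallback sets out from 21 and comes back at 25, skipping 23 and 24. Alcohol 21 is converted with MsCl/Et3N into the mesylate methyl (2E,6S)-6-[(methylsulfonyl)oxy]-6-{(2S,5R)-5-[(7Z,9E)-tetradeca-7,9,13-trien-1-yl]oxolan-2-yl}hex-2-enoate F2. F2 is treated with 50% aqueous H2O2 and KOH in MeOH/THF at 0 °C (classical perhydrolysis of a sulfonate with inversion, using the small hydroperoxide anion itself). The peroxide anion formed closes onto the enoate in the same flask, and 25 is isolated by HPLC from its C3 epimer.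

Step 9 (Re2O7 oxidative cyclisation). Perrhenic acid traces may isomerise the (Z,E)-diene, and trans selectivity or yield may fall short on this polyene. The fallback sets out from 20 and comes back at 21. It replaces the concerted syn cyclisation by a hydroxyl-directed epoxidation, anti ring closure and inversion at C6. VO(acac)2 (5 mol%) and tBuOOH in CH2Cl2 epoxidise only the alkene within reach of the C10 hydroxyl, giving methyl (2E,6R,7R,10R,17Z,19E)-6,7-epoxy-10-hydroxytetracosa-2,17,19,23-tetraenoate F3 (with its 6S,7S diastereomer). Catalytic camphorsulfonic acid then effects 5-exo opening with inversion at C7 to the erythro alcohol methyl (2E,6R)-6-hydroxy-6-{(2S,5R)-5-[(7Z,9E)-tetradeca-7,9,13-trien-1-yl]oxolan-2-yl}hex-2-enoate F4, which is separated from the cis-oxolane arising from the other epoxide. Mitsunobu inversion (ClCH2CO2H, PPh3, diisopropyl azodicarboxylate, THF) gives methyl (2E,6S)-6-[(chloroacetyl)oxy]-6-{(2S,5R)-5-[(7Z,9E)-tetradeca-7,9,13-trien-1-yl]oxolan-2-yl}hex-2-enoate F5. The chloroacetate is removed under near-neutral conditions (thiourea, NaHCO3, EtOH) to give 21 without exposing the hydroxy enoate to strong base.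

**Further compounds**
F1 | step 12 | methyl 2-[(3S,6R)-6-{(2S,5R)-5-[(7Z,9E)-tetradeca-7,9,13-trien-1-yl]oxolan-2-yl}-1,2-dioxan-3-yl]acetate | C=CCC/C=C/C=C\CCCCCC[C@@H]1CC[C@@H]([C@H]2CC[C@@H](CC(=O)OC)OO2)O1
F2 | step 10 | methyl (2E,6S)-6-[(methylsulfonyl)oxy]-6-{(2S,5R)-5-[(7Z,9E)-tetradeca-7,9,13-trien-1-yl]oxolan-2-yl}hex-2-enoate | C=CCC/C=C/C=C\CCCCCC[C@@H]1CC[C@@H]([C@@H](OS(C)(=O)=O)CC/C=C/C(=O)OC)O1
F3 | step 9 | methyl (2E,6R,7R,10R,17Z,19E)-6,7-epoxy-10-hydroxytetracosa-2,17,19,23-tetraenoate | C=CCC/C=C/C=C\CCCCCC[C@@H](O)CC[C@H]1O[C@@H]1CC/C=C/C(=O)OC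
F4 | step 9 | methyl (2E,6R)-6-hydroxy-6-{(2S,5R)-5-[(7Z,9E)-tetradeca-7,9,13-trien-1-yl]oxolan-2-yl}hex-2-enoate | C=CCC/C=C/C=C\CCCCCC[C@@H]1CC[C@@H]([C@H](O)CC/C=C/C(=O)OC)O1
F5 | step 9 | methyl (2E,6S)-6-[(chloroacetyl)oxy]-6-{(2S,5R)-5-[(7Z,9E)-tetradeca-7,9,13-trien-1-yl]oxolan-2-yl}hex-2-enoate | C=CCC/C=C/C=C\CCCCCC[C@@H]1CC[C@@H]([C@@H](OC(=O)CCl)CC/C=C/C(=O)OC)O1
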